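## Retrosynthetic overview

1. In the ten-membered ring, the ketone carbon C5 and the tertiary carbinol carbon C10 (CH3, OH) face each other 1,6 along both paths (C5-C6-C7-C8-C9-C10 and C5-C4-C3-C2-C1-C10). The target is therefore a eudesmane whose C5–C10 ring-fusion bond has been replaced by C5=O and HO–C10, and a retro-Criegee cut leads back to a cis-decalin 5-hydroperoxide.
2. The 6-isobutyrate comes from SN2 inversion of a 6-bromide, which also blocks migration of C6 in the key step. Both 5-OOH and 6-Br come from a Δ5 alkene (Br2, then Ag+/H2O2).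
3. All other ring stereocentres are set on the rigid decalin: 8-O by enolate oxidation, 9-O by directed reduction, and the trans α-methylene lactone from an isopropenyl group (SeO2, MnO2).
4. The decalin is assembled from (R)-carvone (C5–C10 and C11–C14; C7 is bought) and a C5 chain made from (S)-epichlorohydrin and vinyl Grignard (C1–C4 and C15; C2 is bought). The two are joined by alkylative 1,3-carbonyl transposition, then intramolecular deconjugative alkylation sets the C10 quaternary centre by relay from C4.
5. Ring order: B (bought), then A (step 6), then the lactone (step 10), then the ten-membered ring by cutting the A/B fusion bond (step 14).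

Key step: step 14

**Remark on numbering.**
- C5 is the ketone carbon and C6 is CH(O-isobutyryl).
- C7 is the CH bearing C11, and C8 is CH(O-lactone).
- C9 is CH(O-angeloyl), and C10 is C(CH3)(OH).
- C1 is CH2, C2 is CHOH and C3 is CH2.
- C4 is CH(CH3).
- C14 is the CH3 on C10, and C15 is the CH3 on C4.
- C11, C12 and C13 are the lactone C=, C=O and =CH2.
- "Up" means the face that carries C14, and "down" means the other face.
- In this numbering the target is 2S,4S,6S,7R,8R,9S,10S.

**Assumption.** The target is taken as the open hydroxy ketone drawn in the SMILES. Hemiketal tautomers of 25, 27 and 28 interconvert and are not counted as separate compounds.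

## Route

Step 1
Reactants: 1 (S)-epichlorohydrin; 2 vinylmagnesium bromide
Product: 3 (2S)-1-chloropent-4-en-2-ol
Conditions: CuI (10 mol %), THF, −40 °C; H2O
Reagents that add atoms: none
Why: Cu(I)-catalysed Grignard opening of the terminal epoxide at its CH2 (SN2) leaves the C2 stereocentre untouched and delivers all five carbons C1–C4 and C15.

Step 2
Reactants: 3 (2S)-1-chloropent-4-en-2-ol
Product: 4 (2S)-1-chloro-4-iodopentan-2-ol (both C4 epimers)
Conditions: NaI, TMSCl, H2O (0.5 equiv), MeCN, 0 °C to rt
Reagents that add atoms: sodium iodide, [Na+].[I-]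
Why: Markovnikov hydroiodination (ionic HI addition) puts iodine on C4; the epimer mixture is harmless because step 4 is stereoconvergent, and the β-chloro alcohol is too deactivated to be substituted.

Step 3
Reactants: 4 (2S)-1-chloro-4-iodopentan-2-ol
Product: 5 TBS ether of 4 (both C4 epimers)
Conditions: TBSOTf, 2,6-lutidine, CH2Cl2, −78 to 0 °C
Reagents that add atoms: tert-butyldimethylsilyl triflate, CC(C)(C)[Si](C)(C)OS(=O)(=O)C(F)(F)F
Why: Standard O-silylation; the OTBS group is also the internal ligand needed in step 4.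

Step 4
Reactants: 5 TBS ether of 4; 6 (R)-carvone
Product: 8 C5 tertiary allylic alcohol (both C5 epimers), via syn-alkyllithium 7 (not isolated)
Conditions: t-BuLi (2.2 equiv), pentane/Et2O, −100 °C; −50 °C, 30 min; then 6, −100 to −78 °C; H2O
Reagents that add atoms: none
Why: Iodine–lithium exchange, then equilibration of the secondary alkyllithium to the five-membered O→Li chelate with both substituents pseudo-equatorial (stereoconvergent, sets C4 syn to the 2-OTBS group), then 1,2-addition with retention at C4; the δ-chloride should survive because 4-exo-tet closure on a chloride is slow at or below −50 °C, and the new carbinol centre is erased in step 5.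

Step 5
Reactants: 8 C5 tertiary allylic alcohol
Product: 9 transposed enone (C9=O, C10(CH3)=C5, chain on C5)
Conditions: PCC (2.5 equiv), 4 Å MS, CH2Cl2, rt
Reagents that add atoms: pyridinium chlorochromate, [O-][Cr](=O)(=O)Cl.c1cc[nH+]cc1
Why: Oxidative 1,3-transposition of a tertiary allylic alcohol (chromate ester, [3,3] shift, oxidation) moves the oxygen from C5 to C9 under non-basic conditions, so C4, C2 and C7 are untouched.

Step 6
Reactants: 9 transposed enone
Product: 11 octalone (C9=O; C5=C6; 14-CH3 up; 15-CH3 down; 2-OTBS up; 7-isopropenyl down), via potassium dienolate 10 (not isolated)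
Conditions: KOt-Bu (1.1 equiv), NaI (cat.), THF/t-BuOH, 0 °C to rt
Reagents that add atoms: none
Why: Intramolecular deconjugative α-alkylation of an extended enolate (6-(enolexo)-exo-tet) closes ring A; γ-deprotonation at the C6 methylene rather than the hindered C4–H keeps C4 and places the alkene at C5=C6, and the chair-like transition state with 15-CH3 equatorial brings C1 to the lower face of C10, since the other face would require a syn-diaxial C14/C15 contact.

Step 7
Reactants: 11 octalone
Product: 13 8-hydroxy ketone (8-OH up), via potassium enolate 12 (not isolated)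
Conditions: KHMDS, THF, −78 °C; 2-(phenylsulfonyl)-3-phenyloxaziridine; AcOH
Reagents that add atoms: 2-(phenylsulfonyl)-3-phenyloxaziridine, O=S(=O)(c1ccccc1)N1OC1c1ccccc1
Why: Davis oxidation of the only possible enolate (C10 is quaternary); the oxidant reaches C8 anti to the adjacent isopropenyl group, which places 8-OH trans to the C7 substituent.

Step 8
Reactants: 13 8-hydroxy ketone
Product: 14 8,9-trans-diol (8-OH up, 9-OH down)
Conditions: Me4NBH(OAc)3, MeCN/AcOH, −30 °C
Reagents that add atoms: none
Why: Hydroxy-directed triacetoxyborohydride reduction (Evans–Saksena type) delivers hydride from the face of 8-OH, which is also the axial trajectory away from the axial C1 methylene, giving the equatorial 9-OH trans to both 8-OH and C14.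

Step 9
Reactants: 14 8,9-trans-diol
Product: 15 triol (C12 allylic alcohol)
Conditions: SeO2 (0.3 equiv), t-BuOOH, CH2Cl2, 0 °C to rt
Reagents that add atoms: tert-butyl hydroperoxide, CC(C)(C)OO
Why: Catalytic SeO2 allylic oxidation (ene, then [2,3] shift) attacks the methyl of the 1,1-disubstituted alkene, while the C5=C6 alkene offers only hindered allylic methines (H4, H7).

Step 10
Reactants: 15 triol
Product: 18 trans-fused α-methylene-γ-lactone with free 9-OH, via hydroxy enal 16 (not isolated), via lactol 17 (not isolated)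
Conditions: MnO2 (excess), CH2Cl2, rt
Reagents that add atoms: none
Why: MnO2 oxidises only the allylic primary alcohol; the enal is trapped by the equatorial 8-OH as a γ-lactol that is oxidised on to the lactone, while 9-OH is not allylic and cannot reach C12 from its 1,3-diequatorial position.

Step 11
Reactants: 18 lactone alcohol; 19 angelic acid
Product: 20 9-angelate (Δ5-octalin lactone)
Conditions: 19, 2,4,6-trichlorobenzoyl chloride, Et3N, toluene, rt; then 18, 80 °C
Reagents that add atoms: none
Why: Yamaguchi-type mixed-anhydride acylation without DMAP is the usual way to place an angelate on a hindered secondary alcohol without Z-to-E isomerisation.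

Step 12
Reactants: 20 9-angelate
Product: 21 5,6-dibromide (5-Br up, 6-Br down)
Conditions: Br2 (1.0 equiv), CH2Cl2, −78 °C
Reagents that add atoms: bromine, BrBr
Why: Electrophilic anti-addition; the trans lactone locks ring B with C1 axial on C10, so Br+ adds to the open upper face and bromide opens the bromonium ion diaxially at C6 from below (Fürst–Plattner rule, as in Δ5-steroids), while the two acrylate-type alkenes are too electron-poor to compete.

Step 13
Reactants: 21 5,6-dibromide
Product: 22 β-bromo hydroperoxide (cis-decalin; 5-OOH up, 6-Br down)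
Conditions: AgO2CCF3 (1.05 equiv), anhydrous H2O2 in Et2O (10 equiv), −78 to −30 °C, dark
Reagents that add atoms: hydrogen peroxide, OO
Why: Silver-assisted perhydrolysis of a tertiary bromide; Ag+ removes 5-Br with anchimeric help from the antiperiplanar 6-Br (bromonium ion on the lower face), and H2O2 attacks the tertiary C5 from above (Markovnikov and diaxial), while the secondary 6-Br is kept for step 15.

Step 14
Reactants: 22 β-bromo hydroperoxide
Product: 25 ten-membered 6-bromo-10-hydroxy-5-ketone (6-Br down; 10S), via pertrifluoroacetate 23 (not isolated), via bridged acylal 24 (not isolated)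
Conditions: (CF3CO)2O, CH2Cl2, −78 °C, then 2,6-lutidine, −78 to 0 °C; THF/pH 7 buffer, 0 °C
Reagents that add atoms: trifluoroacetic anhydride, O=C(OC(=O)C(F)(F)F)C(F)(F)F (acyl group of 23 and 24, lost again); water, O (ketone oxygen on hydrolysis)
Why: O-Trifluoroacetylation turns 5-OOH into perester 23, whose O–O bond ionises while the antiperiplanar C5–C10 σ-bond shifts from C5 to the proximal oxygen (1,2-C-to-O shift); the oxocarbenium/trifluoroacetate pair collapses to acylal 24, and buffered hydrolysis opens it to the C5 ketone and the C10 alcohol. The closest known reaction is the Criegee rearrangement of 9-decalyl peresters to 1-acyloxy-1,6-epoxycyclodecanes and then 6-hydroxycyclodecanone, which cleaves the same bond in the same ring system. No ring is closed by C–C bond formation: the zero-atom bridge of the 6/6 system is replaced by a one-atom oxygen bridge (bicyclo[4.4.0] to 11-oxabicyclo[4.4.1]), and hydrolysis of that bridge reveals the ten-membered carbocycle. C10 is the only stereocentre that changes bonds and, as the migrating carbon, it keeps its configuration (oxygen takes the place of C5), so the quaternary centre from step 6 becomes the 10S carbinol; C5 is erased, and C2, C4 and C6–C9 are spectators. The step needs migration of C10 rather than C4 or C6: C10 is the only tertiary alkyl group, C6 is deactivated by bromine, the only uncongested rotamer of the axial perester points the O–O bond outwards and antiperiplanar to C5–C10, and loss of the syn-diaxial C14/2-OTBS and C1/6-Br contacts helps. Acylation at −78 °C before base is added should outrun base-induced dioxetane closure of the β-bromo hydroperoxide.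

Step 15
Reactants: 25 bromo hydroxy ketone; 26 sodium isobutyrate
Product: 27 2-O-TBS derivative of the target
Conditions: 26 (3 equiv), 15-crown-5 (cat.), DMF, 0 °C to rt
Reagents that add atoms: none
Why: Carbonyl-accelerated SN2 displacement of an α-bromo ketone by a carboxylate proceeds with inversion (6-Br down to 6-O-isobutyryl up), and the weakly basic nucleophile should spare H4 and the tertiary alcohol.

Step 16
Reactants: 27 2-O-TBS derivative of the target
Product: 28 target
Conditions: HF·pyridine, THF, 0 °C to rt
Reagents that add atoms: none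
Why: Acidic fluoride desilylation tolerates both esters, the lactone and the α-acyloxy ketone and touches no stereocentre.

## Compound list

1 | (S)-epichlorohydrin | ClC[C@@H]1CO1 | starting material
2 | vinylmagnesium bromide | C=C[Mg]Br | starting material
3 | (2S)-1-chloropent-4-en-2-ol | ClC[C@@H](O)CC=C | intermediate
4 | (2S)-1-chloro-4-iodopentan-2-ol, both C4 epimers | ClC[C@@H](O)CC(C)I | intermediate
5 | tert-butyl{[(2S)-1-chloro-4-iodopentan-2-yl]oxy}dimethylsilane, both C4 epimers | ClC[C@@H](O[Si](C)(C)C(C)(C)C)CC(C)I | intermediate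
6 | (R)-(−)-carvone | CC1=CC[C@H](CC1=O)C(C)=C | starting material
7 | O-chelated syn-alkyllithium (Li on C4 syn to 2-OTBS) | ClC[C@@H](O[Si](C)(C)C(C)(C)C)C[C@@H]([Li])C | intermediate
8 | C5 tertiary allylic alcohol, 1,2-adduct of 7 to 6, C5 epimers | CC1=CC[C@H](CC1(O)[C@@H](C)C[C@H](O[Si](C)(C)C(C)(C)C)CCl)C(C)=C | intermediate
9 | transposed enone, C9=O, C10=C5, chain on C5 | CC1=C([C@@H](C)C[C@H](O[Si](C)(C)C(C)(C)C)CCl)C[C@H](C(C)=C)CC1=O | intermediate
10 | potassium dienolate of 9 (C9-O−, C9=C10, C5=C6) | [K+].[O-]C1=C(C)C([C@@H](C)C[C@H](O[Si](C)(C)C(C)(C)C)CCl)=C[C@H](C(C)=C)C1 | intermediate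
11 | octalone: C9=O, C5=C6, 14-CH3 up, 15-CH3 down, 2-OTBS up, 7-isopropenyl down | C[C@H]1C[C@H](O[Si](C)(C)C(C)(C)C)C[C@]2(C)C1=C[C@H](C(C)=C)CC2=O | intermediate
12 | potassium C8=C9 enolate of 11 | C[C@H]1C[C@H](O[Si](C)(C)C(C)(C)C)C[C@]2(C)C1=C[C@H](C(C)=C)C=C2[O-].[K+] | intermediate
13 | 8-hydroxy ketone, 8-OH up | C[C@H]1C[C@H](O[Si](C)(C)C(C)(C)C)C[C@]2(C)C1=C[C@H](C(C)=C)[C@@H](O)C2=O | intermediate
14 | 8,9-trans-diol, 8-OH up, 9-OH down | C[C@H]1C[C@H](O[Si](C)(C)C(C)(C)C)C[C@]2(C)C1=C[C@H](C(C)=C)[C@@H](O)[C@@H]2O | intermediate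
15 | triol with C12 allylic alcohol | C[C@H]1C[C@H](O[Si](C)(C)C(C)(C)C)C[C@]2(C)C1=C[C@H](C(=C)CO)[C@@H](O)[C@@H]2O | intermediate
16 | hydroxy enal (C12 aldehyde) | C[C@H]1C[C@H](O[Si](C)(C)C(C)(C)C)C[C@]2(C)C1=C[C@H](C(=C)C=O)[C@@H](O)[C@@H]2O | intermediate
17 | γ-lactol (C12 epimers) | C[C@H]1C[C@H](O[Si](C)(C)C(C)(C)C)C[C@]2(C)C1=C[C@@H]3C(=C)C(O)O[C@H]3[C@@H]2O | intermediate
18 | trans-fused α-methylene-γ-lactone, free 9-OH | C[C@H]1C[C@H](O[Si](C)(C)C(C)(C)C)C[C@]2(C)C1=C[C@@H]3C(=C)C(=O)O[C@H]3[C@@H]2O | intermediate
19 | angelic acid, (Z)-2-methylbut-2-enoic acid | C/C=C(/C)C(=O)O | starting material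
20 | 9-angelate, Δ5-octalin lactone | C[C@H]1C[C@H](O[Si](C)(C)C(C)(C)C)C[C@]2(C)C1=C[C@@H]3C(=C)C(=O)O[C@H]3[C@@H]2OC(=O)/C(C)=C\C | intermediate
21 | 5,6-dibromide, 5-Br up, 6-Br down | C[C@H]1C[C@H](O[Si](C)(C)C(C)(C)C)C[C@]2(C)[C@@]1(Br)[C@H](Br)[C@@H]3C(=C)C(=O)O[C@H]3[C@@H]2OC(=O)/C(C)=C\C | intermediate
22 | cis-decalin β-bromo hydroperoxide, 5-OOH up, 6-Br down | C[C@H]1C[C@H](O[Si](C)(C)C(C)(C)C)C[C@]2(C)[C@@]1(OO)[C@H](Br)[C@@H]3C(=C)C(=O)O[C@H]3[C@@H]2OC(=O)/C(C)=C\C | intermediate
23 | C5 pertrifluoroacetate | C[C@H]1C[C@H](O[Si](C)(C)C(C)(C)C)C[C@]2(C)[C@@]1(OOC(=O)C(F)(F)F)[C@H](Br)[C@@H]3C(=C)C(=O)O[C@H]3[C@@H]2OC(=O)/C(C)=C\C | intermediate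
24 | bridged acylal, 5,10-epoxy (11-oxabicyclo[4.4.1]undecane) 5-trifluoroacetate | C[C@H]1C[C@H](O[Si](C)(C)C(C)(C)C)C[C@]2(C)O[C@@]1(OC(=O)C(F)(F)F)[C@H](Br)[C@@H]3C(=C)C(=O)O[C@H]3[C@@H]2OC(=O)/C(C)=C\C | intermediate
25 | ten-membered 6-bromo-10-hydroxy-5-ketone, 6-Br down, 10S | C=C1C(=O)O[C@@H]2[C@@H]1[C@@H](Br)C(=O)[C@@H](C)C[C@H](O[Si](C)(C)C(C)(C)C)C[C@](C)(O)[C@H]2OC(=O)/C(C)=C\C | intermediate
26 | sodium isobutyrate | CC(C)C(=O)[O-].[Na+] | starting material
27 | 2-O-TBS derivative of the target | C=C1C(=O)O[C@@H]2[C@@H]1[C@H](OC(=O)C(C)C)C(=O)[C@@H](C)C[C@H](O[Si](C)(C)C(C)(C)C)C[C@](C)(O)[C@H]2OC(=O)/C(C)=C\C | intermediate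
28 | target | C=C1C(=O)O[C@@H]2[C@@H]1[C@H](OC(=O)C(C)C)C(=O)[C@@H](C)C[C@H](O)C[C@](C)(O)[C@H]2OC(=O)/C(C)=C\C | target

## Step count and risks

Total step count: 16. Longest linear sequence: 16 steps (1 to 28); 13 steps from (R)-carvone.

**Risk 1, step 14.** The β-acyloxy group on C9 lowers the migratory aptitude of C10. Migration of C4 (cleavage of ring A) or simple heterolysis at C5 followed by elimination could therefore compete with the wanted shift.

**Risk 2, step 13.** The product can react further with silver ion or adventitious base, closing to a dioxetane that then cleaves C5–C6. The C5 cation can also lose a proton.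

The fallback replaces the bromide handle with an oxygen handle and sets out from 20.
- NBS in aqueous THF (cat. HClO4) should give, by diaxial opening, the bromohydrin F1 (5-Br up, 6-OH down).
- DBU closes it to the lower-face 5,6-epoxide F2.
- Phosphomolybdic-acid-catalysed perhydrolysis (ethereal H2O2) opens the epoxide at the tertiary C5 from above to give the 5-hydroperoxy-6-ol F3.
- Excess trifluoroacetic anhydride at −78 °C acylates both O–H groups before warming triggers the same Criegee shift. Buffered methanolysis then gives the 6-epi hydroxy ketone F4 (6-OH down).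
- Mitsunobu esterification with isobutyric acid (PPh3, DIAD) inverts C6 and returns to the route at 27.

**Risk 3, step 6.** Three processes could go wrong here:
- proton transfer to the C4-derived dienolate, which loses the C4 centre and gives a Δ4 alkene;
- base-induced aromatisation of the isopropenyl enone;
- eroded facial selectivity at C10, because the wanted transition state carries an axial OTBS group.

The fallback installs the C8 oxygen first, as a second control element, and sets out from 9.
- Kinetic α′-deprotonation (KHMDS, −78 °C) and Davis oxidation anti to the isopropenyl group give the 8-hydroxy enone F5.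
- TESCl/imidazole gives the 8-OTES enone F6. A(1,2) strain with the enolate oxygen pushes its silyloxy group pseudo-axial on the upper face, 1,3 to C10.
- KOt-Bu then closes ring A from the lower face to give the 8-OTES octalone F7.
- Selective TES removal (PPTS, MeOH) returns to the route at 13.

## Further compounds

F1 | step 13 | bromohydrin (5-Br up, 6-OH down) | C[C@H]1C[C@H](O[Si](C)(C)C(C)(C)C)C[C@]2(C)[C@@]1(Br)[C@H](O)[C@@H]3C(=C)C(=O)O[C@H]3[C@@H]2OC(=O)/C(C)=C\C
F2 | step 13 | lower-face 5,6-epoxide | C[C@H]1C[C@H](O[Si](C)(C)C(C)(C)C)C[C@]2(C)[C@@]14O[C@@H]4[C@@H]3C(=C)C(=O)O[C@H]3[C@@H]2OC(=O)/C(C)=C\C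
F3 | step 13 | 5-hydroperoxy-6-ol (5-OOH up, 6-OH down) | C[C@H]1C[C@H](O[Si](C)(C)C(C)(C)C)C[C@]2(C)[C@@]1(OO)[C@H](O)[C@@H]3C(=C)C(=O)O[C@H]3[C@@H]2OC(=O)/C(C)=C\C
F4 | step 13 | 6-epi hydroxy ketone (6-OH down) | C=C1C(=O)O[C@@H]2[C@@H]1[C@@H](O)C(=O)[C@@H](C)C[C@H](O[Si](C)(C)C(C)(C)C)C[C@](C)(O)[C@H]2OC(=O)/C(C)=C\C
F5 | step 6 | 8-hydroxy enone (8-OH up) | CC1=C([C@@H](C)C[C@H](O[Si](C)(C)C(C)(C)C)CCl)C[C@H](C(C)=C)[C@@H](O)C1=O
F6 | step 6 | 8-OTES enone | CC1=C([C@@H](C)C[C@H](O[Si](C)(C)C(C)(C)C)CCl)C[C@H](C(C)=C)[C@@H](O[Si](CC)(CC)CC)C1=O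
F7 | step 6 | 8-OTES octalone | C[C@H]1C[C@H](O[Si](C)(C)C(C)(C)C)C[C@]2(C)C1=C[C@H](C(C)=C)[C@@H](O[Si](CC)(CC)CC)C2=O
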